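**Plan**

- The target is (S)-4-hydroxy-2-octadecanoylcyclohexane-1,3-dione, drawn as one enol. In dione numbering, C2 carries the acyl group and C4 the hydroxyl.
- Retrosynthesis first masks the C3 oxygen as an ethyl enol ether and the C4 hydroxyl as a benzyloxymethyl (BOM) acetal. It then cuts C1–C2 and C3–C4 together, and last the acyl–alkyne bond.
- The enabling feature is that the ketone carbon C1 and the carbinol carbon C4 are bridged by the C6–C5 ethylene. O=C1–C6–C5–C4–O is therefore a 2-oxycyclobutanone once a temporary C1–C4 bond is drawn, and C2–C3 is the triple bond of an acyl ynol ether.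
- Forward, the stearoyl chain is first joined to ethoxyacetylene. The six-membered ring then arises in one nickel-catalyzed [4+2] ring expansion that breaks the strained C1–C4 bond. Last, the enol ether and the acetal are removed.
- The single stereocenter comes from a lipase resolution of 2-hydroxycyclobutanone and is carried through the ring expansion with retention.

Key step: step 5

Assumption: Candida antarctica lipase B is taken to follow the usual secondary-alcohol preference with the ring carbonyl carbon as the large substituent, so that the (R)-alcohol is acetylated and the (S)-alcohol is left.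

**Route**

Step 1
Reactants: 1 1,2-bis(trimethylsilyloxy)cyclobut-1-ene
Product: 2 rac-2-hydroxycyclobutan-1-one
Conditions: MeOH (dry, degassed), N2, rt; distillation
Reagents that add atoms: none
Why: Methanolysis of both O–Si bonds of the acyloin enediol bis-silyl ether releases the enediol, which tautomerizes to the α-hydroxy ketone (silyl ether solvolysis).

Step 2
Reactants: 2 rac-2-hydroxycyclobutan-1-one
Product: 3 (S)-2-hydroxycyclobutan-1-one
Conditions: Novozym 435 (immobilized Candida antarctica lipase B), vinyl acetate, MTBE, 25 °C, stopped just past half conversion; chromatography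
Reagents that add atoms: none
Why: Lipase-catalyzed kinetic resolution by enantioselective transesterification of a secondary α-hydroxy ketone should acetylate the (R)-alcohol and leave the (S)-alcohol, whose configuration becomes that of the target carbinol.

Step 3
Reactants: 3 (S)-2-hydroxycyclobutan-1-one
Product: 4 (S)-2-[(benzyloxy)methoxy]cyclobutan-1-one
Conditions: BOMCl, iPr2NEt, CH2Cl2, 0 °C to rt
Reagents that add atoms: benzyl chloromethyl ether (ClCOCc1ccccc1)
Why: O-alkylation of the alcohol with the reactive chloromethyl ether under a hindered amine base does not touch the stereocenter, blocks the α-ketol rearrangement and installs an O,O-chelating acetal that can later be removed by hydrogenolysis.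

Step 4
Reactants: 5 ethoxyacetylene; 6 octadecanoyl chloride
Product: 9 1-ethoxyicos-1-yn-3-one, via lithium ethoxyacetylide 7 (not isolated), via (ethoxyethynyl)zinc chloride 8 (not isolated)
Conditions: n-BuLi, THF, −78 °C; ZnCl2, −78 to 0 °C; then 6, Pd(PPh3)4 (3 mol%), 0 °C to rt; pH 7 buffer work-up, Et3N-deactivated silica
Reagents that add atoms: none
Why: Negishi-type palladium-catalyzed acylation of an alkynylzinc chloride with an acid chloride (oxidative addition to zerovalent palladium, transmetalation, reductive elimination) should give the ynone without 1,2-addition to the product and with no amine present that could add to the push-pull alkyne.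

Step 5
Reactants: 4 (S)-2-[(benzyloxy)methoxy]cyclobutan-1-one; 9 1-ethoxyicos-1-yn-3-one
Product: 10 (S)-4-[(benzyloxy)methoxy]-3-ethoxy-2-octadecanoylcyclohex-2-en-1-one
Conditions: Ni(cod)2 (10 mol%), PCy3 (20 mol%), toluene, 80 °C, 9 (1.5 equiv) added slowly by syringe pump
Reagents that add atoms: none
Why: Proposed new method: zerovalent nickel is expected to couple the strained C=O of 4 with the triple bond of 9 by oxidative cyclization (ketone carbon to the acyl-bearing alkyne carbon, nickel to the carbonyl oxygen and to the ethoxy-bearing carbon), after which β-carbon elimination opens the spiro cyclobutane on the side of the BOM-bearing carbon and C(sp2)–C(sp3) reductive elimination joins that carbon to the ethoxy-bearing carbon, so that the two alkyne carbons are inserted into the C(=O)–CH(O) bond of the cyclobutanone. The closest known reaction is the Ni(cod)2/phosphine-catalyzed intermolecular [4+2] insertion of internal alkynes into the acyl–carbon bond of 3-substituted cyclobutanones and of azetidin-3-ones, which has not been shown for a 2-alkoxycyclobutanone or for an acyl ynol ether. The six-membered ring is closed as a formal [4+2] ring expansion in which the first ring bond forms in a five-membered oxanickelacycle and the second by reductive elimination from a seven-membered nickelacycle, driven by release of the four-membered-ring strain. No new stereocenter is created: the carbinol carbon passes from carbon to nickel and back to carbon with retention at both stages, so the (S) center of 4 becomes the (S) center of 10. The step needs cleavage of the C(=O)–CH(OBOM) bond in preference to the C(=O)–CH2 bond, which the BOM ether should secure by chelating nickel next to the bond to be broken and by stabilizing the α-alkoxyalkyl nickel that results, and it needs one alkyne orientation, which the push-pull polarization of 9 should secure because the acyl-bearing carbon is the nucleophilic terminus (as the β-carbon of ynamides is in nickel oxidative cyclizations with aldehydes). The temperature is held at 80 °C and 9 is added slowly to suppress retro-ene loss of ethylene from the ynol ether and nickel-mediated cyclotrimerization.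

Step 6
Reactants: 10 (S)-4-[(benzyloxy)methoxy]-3-ethoxy-2-octadecanoylcyclohex-2-en-1-one
Product: 12 (S)-4-hydroxy-2-octadecanoylcyclohexane-1,3-dione, via benzyloxymethyl ether 11 (not isolated)
Conditions: 1 M aq HCl, THF, rt; then H2 (1 atm), 10% Pd/C, same pot
Reagents that add atoms: water (O)
Why: Dilute acid should hydrolyze the vinylogous ethyl ester by addition–elimination of water at the ethoxy-bearing carbon, and hydrogenolysis of the benzyl C–O bond then releases a hemiformal that loses formaldehyde, under conditions mild enough to spare the α-ketol stereocenter and to avoid dehydration to the acylresorcinol.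

**Compound list**

1 | 1,2-bis(trimethylsilyloxy)cyclobut-1-ene | C[Si](C)(C)OC1=C(O[Si](C)(C)C)CC1 | starting material
2 | rac-2-hydroxycyclobutan-1-one | OC1CCC1=O | intermediate
3 | (S)-2-hydroxycyclobutan-1-one | O[C@H]1CCC1=O | intermediate
4 | (S)-2-[(benzyloxy)methoxy]cyclobutan-1-one | O=C1CC[C@@H]1OCOCc2ccccc2 | intermediate
5 | ethoxyacetylene | CCOC#C | starting material
6 | octadecanoyl chloride (stearoyl chloride) | CCCCCCCCCCCCCCCCCC(=O)Cl | starting material
7 | lithium ethoxyacetylide | [Li]C#COCC | intermediate
8 | (ethoxyethynyl)zinc chloride | Cl[Zn]C#COCC | intermediate
9 | 1-ethoxyicos-1-yn-3-one | CCCCCCCCCCCCCCCCCC(=O)C#COCC | intermediate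
10 | (S)-4-[(benzyloxy)methoxy]-3-ethoxy-2-octadecanoylcyclohex-2-en-1-one | CCCCCCCCCCCCCCCCCC(=O)C1=C(OCC)[C@@H](OCOCc2ccccc2)CCC1=O | intermediate
11 | (S)-4-[(benzyloxy)methoxy]-2-octadecanoylcyclohexane-1,3-dione (enol form) | CCCCCCCCCCCCCCCCCC(=O)C1=C(O)CC[C@H](OCOCc2ccccc2)C1=O | intermediate
12 | (S)-4-hydroxy-2-octadecanoylcyclohexane-1,3-dione (enol form as drawn) | CCCCCCCCCCCCCCCCCC(=O)C1=C(O)CC[C@H](O)C1=O | target

**Step count and risks**

Total step count: 6. Longest linear sequence: 5 steps (steps 1, 2, 3, 5, 6 from compound 1).

Steps most likely to fail:

1. Step 5 (proposed new method). The β-carbon elimination may take the less hindered CH2 instead of the oxygenated carbon, the alkyne may insert in the reverse orientation, or the ynone may be consumed by cyclotrimerization or ethylene loss before it meets the ketone. The fallback uses known chemistry and takes the stereocenter from the chiral pool; it sets out from octadecanoyl chloride 6 and comes back at the target 12. Lithium dimethylcuprate (Me2CuLi, Et2O, −78 °C) converts 6 into nonadecan-2-one F1. Commercial (S)-5-oxotetrahydrofuran-2-carboxylic acid (derived from L-glutamic acid) is converted with oxalyl chloride and catalytic DMF into (S)-5-oxotetrahydrofuran-2-carbonyl chloride F2. The kinetic lithium enolate of F1 (LDA, THF, −78 °C, two equivalents) is C-acylated by F2 to give (S)-5-(3-oxoicosanoyl)dihydrofuran-2(3H)-one F3. KOtBu (2.2 equiv, THF, 0 °C) then drives an intramolecular Claisen condensation of the diketone carbon onto the lactone carbonyl, which closes the six-membered ring and releases the C4 alkoxide; acidification gives 12. The diketone is held as its enolate throughout, which protects the adjacent stereocenter.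

2. Step 2. The lipase may discriminate the two enantiomers of the small, nearly symmetric ring poorly, or may show the reverse preference. The fallback replaces resolution by desymmetrization; it sets out from 2 and comes back at 4. NaBH4 in MeOH reduces 2, and the meso isomer cis-cyclobutane-1,2-diol F4 is separated from the trans diol. Catalytic enantioselective monobenzoylation (BzCl, Cu(OTf)2, Ph-BOX ligand of the antipode that acylates the pro-R hydroxyl, K2CO3, CH2Cl2) gives (1R,2S)-2-hydroxycyclobutyl benzoate F5. BOMCl and iPr2NEt give (1R,2S)-2-[(benzyloxy)methoxy]cyclobutyl benzoate F6. K2CO3 in MeOH removes the benzoate to give (1R,2S)-2-[(benzyloxy)methoxy]cyclobutan-1-ol F7, and Dess–Martin periodinane oxidizes it to 4.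

3. Step 4. The ynol ether may be lost by zinc chloride-assisted addition of chloride or water across the polarized triple bond, or the acyl palladium intermediate may give ketene-derived or decarbonylated material. The fallback replaces the cross-coupling by an ionic 1,2-addition; it sets out from 6 and comes back at 9. N,O-Dimethylhydroxylamine hydrochloride and pyridine in CH2Cl2 convert 6 into N-methoxy-N-methyloctadecanamide F8. Lithium ethoxyacetylide 7 (from 5 and n-BuLi, THF, −78 °C) adds once to F8, and the stable chelate is collapsed by inverse quench into cold aqueous NaHSO4, so that the liberated amine is protonated before it can add to 9.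

**Further compounds**

F1 | step 5 | nonadecan-2-one | CCCCCCCCCCCCCCCCCC(C)=O
F2 | step 5 | (S)-5-oxotetrahydrofuran-2-carbonyl chloride | O=C1CC[C@@H](C(=O)Cl)O1
F3 | step 5 | (S)-5-(3-oxoicosanoyl)dihydrofuran-2(3H)-one | CCCCCCCCCCCCCCCCCC(=O)CC(=O)[C@@H]1CCC(=O)O1
F4 | step 2 | cis-cyclobutane-1,2-diol (meso) | O[C@H]1CC[C@H]1O
F5 | step 2 | (1R,2S)-2-hydroxycyclobutyl benzoate | O[C@H]1CC[C@H]1OC(=O)c2ccccc2
F6 | step 2 | (1R,2S)-2-[(benzyloxy)methoxy]cyclobutyl benzoate | c1ccccc1COCO[C@H]2CC[C@H]2OC(=O)c3ccccc3
F7 | step 2 | (1R,2S)-2-[(benzyloxy)methoxy]cyclobutan-1-ol | c1ccccc1COCO[C@H]2CC[C@H]2O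
F8 | step 4 | N-methoxy-N-methyloctadecanamide | CCCCCCCCCCCCCCCCCC(=O)N(C)OC
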